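**Retrosynthetic overview**
1. Feature: ring C is a 5-substituted resorcinol, with O on C3' and C5' and C1' bonded to the methine C3 of the dihydrobenzofuran. A 3-substituted cyclobutenone and an alkoxyacetylene give exactly this 1,3,5-pattern, so C3 is fixed first as an ester-bearing centre and ring C is grown on it.
2. Last disconnections: five O-alkyl bonds (BBr3) and the C5–vinyl bond of ring A (Heck reaction of the aryl chloride with 3,5-dimethoxystyrene, which brings ring D).
3. Key disconnection: ring C is cut at C2'–C3' and C4'–C5' into a cyclobutenone carried on C3 and ethoxyacetylene.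
4. The cyclobutenone goes back to a C3-ethynyl group and dichloroketene, and the alkyne to the aldehyde and the trans C3 methyl ester.
5. The dihydrofuran ring is cut at C2–C3 (enantioselective rhodium-carbene C–H insertion of a veratryl aryl ether). Ring order: rings A, B (catechol) and D are bought, then the dihydrofuran ring, the four-membered ring and ring C are formed.

Key step: step 10

Assumption: for 2-(benzyloxy)phenyl diazoacetates the S-configured phthaloyl-tert-leucinate catalyst is taken to lead to the 2R series, so its mirror image Rh2(R-PTTL)4 (dirhodium tetrakis[N-phthaloyl-(R)-tert-leucinate]) is specified for the 2S target; the sense is to be checked on the trans ester by anomalous-dispersion crystallography (chlorine), and the antipodal catalyst is to be used if it proves opposite.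

**Route**

Step 1
Reactants: 1 (5-chloro-2-hydroxyphenyl)acetic acid
Product: 2 methyl (5-chloro-2-hydroxyphenyl)acetate
Conditions: MeOH, H2SO4 (cat.), reflux
Reagents that add atoms: methanol, CO
Why: Fischer esterification in a large excess of methanol should drive the acid to its methyl ester while the phenol stays free for the next step.

Step 2
Reactants: 2 methyl (5-chloro-2-hydroxyphenyl)acetate; 3 veratryl chloride (3,4-dimethoxybenzyl chloride)
Product: 4 methyl {5-chloro-2-[(3,4-dimethoxybenzyl)oxy]phenyl}acetate
Conditions: K2CO3, NaI (cat.), DMF, 40 °C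
Reagents that add atoms: none
Why: Williamson ether synthesis, in which carbonate deprotonates only the phenol and the phenoxide displaces chloride from the activated benzylic halide by SN2, bringing in ring B together with the future C2.

Step 3
Reactants: 4 methyl {5-chloro-2-[(3,4-dimethoxybenzyl)oxy]phenyl}acetate
Product: 5 methyl 2-{5-chloro-2-[(3,4-dimethoxybenzyl)oxy]phenyl}-2-diazoacetate
Conditions: p-ABSA, DBU, MeCN, 0 °C to rt
Reagents that add atoms: 4-acetamidobenzenesulfonyl azide (p-ABSA), CC(=O)Nc1ccc(cc1)S(=O)(=O)N=[N+]=[N-]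
Why: Regitz diazo transfer, for which DBU is basic enough to deprotonate an arylacetate so that the carbanion takes the N2 unit from the sulfonyl azide and gives the donor/acceptor diazo ester.

Step 4
Reactants: 5 methyl 2-{5-chloro-2-[(3,4-dimethoxybenzyl)oxy]phenyl}-2-diazoacetate
Product: 6 methyl (2S,3R)-5-chloro-2-(3,4-dimethoxyphenyl)-2,3-dihydro-1-benzofuran-3-carboxylate (cis)
Conditions: Rh2(R-PTTL)4 (1 mol %), toluene, −60 °C
Reagents that add atoms: none
Why: Enantioselective intramolecular 1,5 C–H insertion of a rhodium-bound donor/acceptor carbene into the benzylic C–H bond next to oxygen closes the five-membered ring at C2–C3, the compact transition state placing ring B and the ester cis, while the chiral carboxylate pocket selects one enantiotopic benzylic hydrogen and one carbene face and so sets C2 (S) and C3 (R).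

Step 5
Reactants: 6 methyl (2S,3R)-5-chloro-2-(3,4-dimethoxyphenyl)-2,3-dihydro-1-benzofuran-3-carboxylate (cis)
Product: 7 methyl (2S,3S)-5-chloro-2-(3,4-dimethoxyphenyl)-2,3-dihydro-1-benzofuran-3-carboxylate (trans)
Conditions: NaOMe (0.3 equiv), MeOH, rt
Reagents that add atoms: none
Why: Base-mediated epimerisation under thermodynamic control, in which only the C3–H (alpha to the ester and benzylic) is exchanged, reprotonation relieves the eclipsing of ester and ring B to give the trans isomer with C2 untouched, and loss of the phenoxide by beta-elimination is disfavoured because the C2–O bond lies in the nodal plane of the deprotonated ester (the reverse of a 5-endo-trig closure).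

Step 6
Reactants: 7 methyl (2S,3S)-5-chloro-2-(3,4-dimethoxyphenyl)-2,3-dihydro-1-benzofuran-3-carboxylate (trans)
Product: 9 (2S,3S)-5-chloro-2-(3,4-dimethoxyphenyl)-2,3-dihydro-1-benzofuran-3-carbaldehyde, via aluminium hemiacetal 8 (not isolated)
Conditions: i-Bu2AlH (1.1 equiv), CH2Cl2, −78 °C; MeOH, then aq. potassium sodium tartrate
Reagents that add atoms: none
Why: Partial ester reduction with i-Bu2AlH, in which the tetrahedral adduct 8 persists at −78 °C until the quench so that the aldehyde is released only when no hydride is left, and neither stereocentre is touched in this non-basic medium.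

Step 7
Reactants: 9 (2S,3S)-5-chloro-2-(3,4-dimethoxyphenyl)-2,3-dihydro-1-benzofuran-3-carbaldehyde
Product: 10 (2S,3S)-5-chloro-2-(3,4-dimethoxyphenyl)-3-ethynyl-2,3-dihydro-1-benzofuran
Conditions: MeC(O)C(N2)P(O)(OMe)2 (1.3 equiv), K2CO3 (2 equiv), MeOH, 0 °C to rt
Reagents that add atoms: dimethyl (1-diazo-2-oxopropyl)phosphonate, COP(=O)(OC)C(=[N+]=[N-])C(C)=O
Why: Seyferth–Gilbert homologation in its Ohira–Bestmann form turns CHO into C≡CH under mild carbonate conditions, and any enolisation of 9 on the way is harmless because C2 is fixed and reprotonation returns the more stable trans arrangement.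

Step 8
Reactants: 10 (2S,3S)-5-chloro-2-(3,4-dimethoxyphenyl)-3-ethynyl-2,3-dihydro-1-benzofuran; 11 trichloroacetyl chloride
Product: 13 4,4-dichloro-3-[(2S,3R)-5-chloro-2-(3,4-dimethoxyphenyl)-2,3-dihydro-1-benzofuran-3-yl]cyclobut-2-en-1-one (same spatial arrangement as 10; the C3 descriptor changes only because CCl2 raises the CIP rank of the new ring), via dichloroketene 12 (not isolated)
Conditions: Zn–Cu couple, Et2O–DME, slow addition of 11, rt
Reagents that add atoms: none
Why: Ketene–alkyne (2+2) cycloaddition, in which zinc dechlorinates 11 to 12, the electrophilic ketene carbonyl carbon bonds to the terminal alkyne carbon so that CCl2 ends next to the substituted carbon, DME ties up ZnCl2 and so shields the benzylic C2–O bond, and no stereocentre takes part.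

Step 9
Reactants: 13 4,4-dichloro-3-[(2S,3R)-5-chloro-2-(3,4-dimethoxyphenyl)-2,3-dihydro-1-benzofuran-3-yl]cyclobut-2-en-1-one
Product: 14 3-[(2S,3S)-5-chloro-2-(3,4-dimethoxyphenyl)-2,3-dihydro-1-benzofuran-3-yl]cyclobut-2-en-1-one
Conditions: Zn dust, AcOH, TMEDA, EtOH, 0 °C to rt
Reagents that add atoms: none
Why: Zinc-mediated reductive dechlorination of an alpha,alpha-dichloro ketone, for which amine-buffered acetic acid supplies protons without being acidic or basic enough to move the ring double bond towards C3 or to open the dihydrofuran, while the aryl chloride is inert to zinc dust.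

Step 10
Reactants: 14 3-[(2S,3S)-5-chloro-2-(3,4-dimethoxyphenyl)-2,3-dihydro-1-benzofuran-3-yl]cyclobut-2-en-1-one; 15 ethoxyacetylene
Product: 20 3-[(2S,3S)-5-chloro-2-(3,4-dimethoxyphenyl)-2,3-dihydro-1-benzofuran-3-yl]-5-ethoxyphenol, via vinylketene 16 (not isolated), via 4-alkenyl-3-ethoxycyclobutenone 17 (not isolated), via dienylketene 18 (not isolated), via cyclohexadienone 19 (not isolated)
Conditions: 15 (4 equiv, ca. 40 wt % in hexanes), toluene, sealed tube, 80 °C, then 110 °C; K2CO3, MeOH, rt
Reagents that add atoms: none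
Why: Danheiser benzannulation, a known pericyclic cascade of cyclobutenones and alkoxyacetylenes: release of ring strain lets 14 open at about 80 °C by a conrotatory 4-electron process (cleavage of C1–C4 of the four-membered ring) to vinylketene 16, whose ketene C=C adds 15 in a (2+2) cycloaddition to give 17. A second 4-electron opening of 17 gives dienylketene 18, ring C is closed by a disrotatory 6-electron electrocyclisation that joins the ketene carbon to the terminal CH2 (bond C5'–C6'), and tautomerisation of cyclohexadienone 19 to the phenol makes the sequence irreversible. In sum the two alkyne carbons are inserted between the former carbonyl carbon and the former =CH of 14, which creates the bonds C4'–C5' and C2'–C3'. The one selectivity needed is the orientation of the (2+2) step, and the polarisation of the ynol ether secures it: the nucleophilic terminal CH bonds to the electrophilic ketene carbonyl carbon, so that OEt (C3') ends meta to OH (C5') and both end meta to C1'. No lasting stereocentre is made (the sp3 ring carbon of 17 is erased on opening), and C2 and C3 are carried through unchanged because the medium is neutral and aprotic, so that the vinylogous, benzylic C3–H is not removed and the C2–O bond is not ionised. The alkyne is used in excess in a closed vessel and the bath is kept at 80 °C until 14 is consumed because 15 is volatile and fragments to ketene and ethene well above 100 °C, and the closing methanolysis frees any product phenol that a ketene has acylated.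

Step 11
Reactants: 20 3-[(2S,3S)-5-chloro-2-(3,4-dimethoxyphenyl)-2,3-dihydro-1-benzofuran-3-yl]-5-ethoxyphenol; 21 3,5-dimethoxystyrene
Product: 22 3-{(2S,3S)-2-(3,4-dimethoxyphenyl)-5-[(E)-2-(3,5-dimethoxyphenyl)ethenyl]-2,3-dihydro-1-benzofuran-3-yl}-5-ethoxyphenol
Conditions: Pd2(dba)3 (2.5 mol %), [HP(t-Bu)3]BF4 (10 mol %), Cy2NMe (2.5 equiv), 1,4-dioxane, 110 °C
Reagents that add atoms: none
Why: Mizoroki–Heck reaction, in which the bulky electron-rich P(t-Bu)3 gives a monoligated zerovalent palladium species able to insert into the electron-rich C5–Cl bond, syn carbopalladation at the terminal styrene carbon and syn beta-hydride elimination give the E-stilbene, and the tertiary amine is too weak a base to touch C3–H or to turn the free phenol into a competing coupling partner.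

Step 12
Reactants: 22 3-{(2S,3S)-2-(3,4-dimethoxyphenyl)-5-[(E)-2-(3,5-dimethoxyphenyl)ethenyl]-2,3-dihydro-1-benzofuran-3-yl}-5-ethoxyphenol
Product: 23 5-[(E)-2-[(2S,3S)-2-(3,4-dihydroxyphenyl)-3-(3,5-dihydroxyphenyl)-2,3-dihydro-1-benzofuran-5-yl]ethenyl]benzene-1,3-diol (CNP0207985.1)
Conditions: BBr3 (12 equiv), CH2Cl2, argon, −78 °C to rt; ice–water
Reagents that add atoms: none
Why: Lewis-acid ether cleavage, in which boron binds each aryl alkyl ether oxygen and bromide attacks the unhindered methyl or ethyl carbon by SN2 so that four methyl ethers and the ethyl ether fall, while the ring ether with its hindered secondary carbon should persist and even a reversible ionisation at C2 would reclose under the control of the untouched C3 to the more stable trans ring.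

**Compound list**
1 | (5-chloro-2-hydroxyphenyl)acetic acid | OC(=O)Cc1cc(Cl)ccc1O | starting material
2 | methyl (5-chloro-2-hydroxyphenyl)acetate | COC(=O)Cc1cc(Cl)ccc1O | intermediate
3 | 3,4-dimethoxybenzyl chloride (veratryl chloride) | COc1ccc(CCl)cc1OC | starting material
4 | methyl {5-chloro-2-[(3,4-dimethoxybenzyl)oxy]phenyl}acetate | COC(=O)Cc1cc(Cl)ccc1OCc1ccc(OC)c(OC)c1 | intermediate
5 | methyl 2-{5-chloro-2-[(3,4-dimethoxybenzyl)oxy]phenyl}-2-diazoacetate | COC(=O)C(=[N+]=[N-])c1cc(Cl)ccc1OCc1ccc(OC)c(OC)c1 | intermediate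
6 | methyl (2S,3R)-5-chloro-2-(3,4-dimethoxyphenyl)-2,3-dihydro-1-benzofuran-3-carboxylate (cis) | Clc1ccc2c(c1)[C@@H](C(=O)OC)[C@@H](c1ccc(OC)c(OC)c1)O2 | intermediate
7 | methyl (2S,3S)-5-chloro-2-(3,4-dimethoxyphenyl)-2,3-dihydro-1-benzofuran-3-carboxylate (trans) | Clc1ccc2c(c1)[C@H](C(=O)OC)[C@@H](c1ccc(OC)c(OC)c1)O2 | intermediate
8 | diisobutylaluminium methyl hemiacetal of aldehyde 9 (C2 and C3 as in 7, hemiacetal carbon undefined; formed in the flask) | Clc1ccc2c(c1)[C@H](C(OC)O[Al](CC(C)C)CC(C)C)[C@@H](c1ccc(OC)c(OC)c1)O2 | intermediate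
9 | (2S,3S)-5-chloro-2-(3,4-dimethoxyphenyl)-2,3-dihydro-1-benzofuran-3-carbaldehyde | Clc1ccc2c(c1)[C@H](C=O)[C@@H](c1ccc(OC)c(OC)c1)O2 | intermediate
10 | (2S,3S)-5-chloro-2-(3,4-dimethoxyphenyl)-3-ethynyl-2,3-dihydro-1-benzofuran | Clc1ccc2c(c1)[C@H](C#C)[C@@H](c1ccc(OC)c(OC)c1)O2 | intermediate
11 | trichloroacetyl chloride | ClC(=O)C(Cl)(Cl)Cl | starting material
12 | dichloroketene (formed in the flask) | ClC(Cl)=C=O | intermediate
13 | 4,4-dichloro-3-[(2S,3R)-5-chloro-2-(3,4-dimethoxyphenyl)-2,3-dihydro-1-benzofuran-3-yl]cyclobut-2-en-1-one | Clc1ccc2c(c1)[C@H](C1=CC(=O)C1(Cl)Cl)[C@@H](c1ccc(OC)c(OC)c1)O2 | intermediate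
14 | 3-[(2S,3S)-5-chloro-2-(3,4-dimethoxyphenyl)-2,3-dihydro-1-benzofuran-3-yl]cyclobut-2-en-1-one | Clc1ccc2c(c1)[C@H](C1=CC(=O)C1)[C@@H](c1ccc(OC)c(OC)c1)O2 | intermediate
15 | ethoxyacetylene | CCOC#C | starting material
16 | vinylketene, 3-(dihydrobenzofuran-3-yl)buta-1,3-dien-1-one (C2 and C3 as in 14; formed in the flask) | Clc1ccc2c(c1)[C@H](C(=C)C=C=O)[C@@H](c1ccc(OC)c(OC)c1)O2 | intermediate
17 | 3-ethoxy-4-[1-(dihydrobenzofuran-3-yl)ethenyl]cyclobut-2-en-1-one (C2 and C3 as in 14, ring sp3 carbon undefined; formed in the flask) | Clc1ccc2c(c1)[C@H](C(=C)C1C(=O)C=C1OCC)[C@@H](c1ccc(OC)c(OC)c1)O2 | intermediate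
18 | dienylketene, 3-ethoxy-5-(dihydrobenzofuran-3-yl)hexa-1,3,5-trien-1-one with ketenyl and alkenyl groups cis (formed in the flask) | Clc1ccc2c(c1)[C@H](C(=C)/C=C(OCC)\C=C=O)[C@@H](c1ccc(OC)c(OC)c1)O2 | intermediate
19 | 3-ethoxy-5-(dihydrobenzofuran-3-yl)cyclohexa-2,4-dien-1-one (formed in the flask) | Clc1ccc2c(c1)[C@H](C1=CC(OCC)=CC(=O)C1)[C@@H](c1ccc(OC)c(OC)c1)O2 | intermediate
20 | 3-[(2S,3S)-5-chloro-2-(3,4-dimethoxyphenyl)-2,3-dihydro-1-benzofuran-3-yl]-5-ethoxyphenol | Clc1ccc2c(c1)[C@H](c1cc(O)cc(OCC)c1)[C@@H](c1ccc(OC)c(OC)c1)O2 | intermediate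
21 | 3,5-dimethoxystyrene | C=Cc1cc(OC)cc(OC)c1 | starting material
22 | 3-{(2S,3S)-2-(3,4-dimethoxyphenyl)-5-[(E)-2-(3,5-dimethoxyphenyl)ethenyl]-2,3-dihydro-1-benzofuran-3-yl}-5-ethoxyphenol | COc1cc(OC)cc(/C=C/c2ccc3c(c2)[C@H](c2cc(O)cc(OCC)c2)[C@@H](c2ccc(OC)c(OC)c2)O3)c1 | intermediate
23 | 5-[(E)-2-[(2S,3S)-2-(3,4-dihydroxyphenyl)-3-(3,5-dihydroxyphenyl)-2,3-dihydro-1-benzofuran-5-yl]ethenyl]benzene-1,3-diol | Oc1cc(O)cc(/C=C/c2ccc3c(c2)[C@H](c2cc(O)cc(O)c2)[C@@H](c2ccc(O)c(O)c2)O3)c1 | target

**Totals**
Total step count: 12. Longest linear sequence: 12 steps (from 1).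

**Steps most likely to fail**

Step 10 (key benzannulation). Three processes may interfere:
- the volatile, heat-sensitive alkyne may be lost before all vinylketene is trapped;
- ketene intermediates may acylate the product phenol;
- a prototropic shift of the ring double bond of 14 towards C3 before ring opening would erase that centre.

In the fallback ring C is brought in intact and not built. Setting out from 7, saponification (LiOH, THF–H2O) should give (2S,3S)-5-chloro-2-(3,4-dimethoxyphenyl)-2,3-dihydro-1-benzofuran-3-carboxylic acid F1. Decarboxylative arylation with 1-bromo-3,5-dimethoxybenzene follows under dual photoredox and nickel catalysis (Ir[dF(CF3)ppy]2(dtbbpy)PF6, NiCl2·glyme, dtbbpy, Cs2CO3, DMF, blue light, rt). It passes through the C3 benzylic radical, which should be arylated on the face away from ring B, while the aryl chloride stays inert beside the aryl bromide. The product should be (2S,3S)-5-chloro-2-(3,4-dimethoxyphenyl)-3-(3,5-dimethoxyphenyl)-2,3-dihydro-1-benzofuran F2. The conditions of step 11 should then give the stilbene hexamethyl ether F3, and the conditions of step 12 bring the material back to the route at 23.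

Step 12 (global dealkylation). Four processes may interfere:
- acid-induced ionisation of the benzylic C2–O bond;
- protonation and oligomerisation of the electron-rich stilbene by HBr;
- incomplete cleavage of the slower ethyl ether;
- air oxidation of the catechol during work-up.

In the fallback the protecting groups are exchanged before the stilbene exists, so that the last step is a mild methanolysis. Setting out from 20, BBr3 in CH2Cl2 should give 4-[(2S,3S)-5-chloro-3-(3,5-dihydroxyphenyl)-2,3-dihydro-1-benzofuran-2-yl]benzene-1,2-diol F4. Ac2O and pyridine convert it into the tetraacetate F5. Heck coupling under the conditions of step 11 with 3,5-diacetoxystyrene (catalogue compound) should give the stilbene hexaacetate F6. K2CO3 (cat.) in degassed MeOH at 0 °C then returns to the route at 23.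

Step 4 (enantioselective C–H insertion). Enantio- and diastereoselectivity may erode because the very electron-rich benzylic C–H bond favours an early, hydride-transfer-like transition state. The sense of induction may also be opposite to the one assumed. In the fallback resolution replaces asymmetric catalysis. Setting out from 5, decomposition with achiral Rh2(OAc)4 (CH2Cl2, rt) should give the racemic cis ester F7, and NaOMe in MeOH converts it into the racemic trans ester F8. The enantiomers are separated by preparative supercritical-fluid chromatography on a polysaccharide carbamate phase. The (2S,3S) enantiomer, assigned by anomalous-dispersion crystallography, rejoins the route at 7.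

**Further compounds**
F1 | step 10 | (2S,3S)-5-chloro-2-(3,4-dimethoxyphenyl)-2,3-dihydro-1-benzofuran-3-carboxylic acid | Clc1ccc2c(c1)[C@H](C(=O)O)[C@@H](c1ccc(OC)c(OC)c1)O2
F2 | step 10 | (2S,3S)-5-chloro-2-(3,4-dimethoxyphenyl)-3-(3,5-dimethoxyphenyl)-2,3-dihydro-1-benzofuran | Clc1ccc2c(c1)[C@H](c1cc(OC)cc(OC)c1)[C@@H](c1ccc(OC)c(OC)c1)O2
F3 | step 10 | (2S,3S)-2-(3,4-dimethoxyphenyl)-3-(3,5-dimethoxyphenyl)-5-[(E)-2-(3,5-dimethoxyphenyl)ethenyl]-2,3-dihydro-1-benzofuran | COc1cc(OC)cc(/C=C/c2ccc3c(c2)[C@H](c2cc(OC)cc(OC)c2)[C@@H](c2ccc(OC)c(OC)c2)O3)c1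
F4 | step 12 | 4-[(2S,3S)-5-chloro-3-(3,5-dihydroxyphenyl)-2,3-dihydro-1-benzofuran-2-yl]benzene-1,2-diol | Clc1ccc2c(c1)[C@H](c1cc(O)cc(O)c1)[C@@H](c1ccc(O)c(O)c1)O2
F5 | step 12 | tetraacetate of F4 | Clc1ccc2c(c1)[C@H](c1cc(OC(C)=O)cc(OC(C)=O)c1)[C@@H](c1ccc(OC(C)=O)c(OC(C)=O)c1)O2
F6 | step 12 | hexaacetate of 23 | CC(=O)Oc1cc(OC(C)=O)cc(/C=C/c2ccc3c(c2)[C@H](c2cc(OC(C)=O)cc(OC(C)=O)c2)[C@@H](c2ccc(OC(C)=O)c(OC(C)=O)c2)O3)c1
F7 | step 4 | racemic methyl cis-5-chloro-2-(3,4-dimethoxyphenyl)-2,3-dihydro-1-benzofuran-3-carboxylate | Clc1ccc2c(c1)[C@@H](C(=O)OC)[C@@H](c1ccc(OC)c(OC)c1)O2.Clc1ccc2c(c1)[C@H](C(=O)OC)[C@H](c1ccc(OC)c(OC)c1)O2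
F8 | step 4 | racemic methyl trans-5-chloro-2-(3,4-dimethoxyphenyl)-2,3-dihydro-1-benzofuran-3-carboxylate | Clc1ccc2c(c1)[C@H](C(=O)OC)[C@@H](c1ccc(OC)c(OC)c1)O2.Clc1ccc2c(c1)[C@@H](C(=O)OC)[C@H](c1ccc(OC)c(OC)c1)O2
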